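The route rests on opening the ten-membered carbocycle at the C9–C10 bond, where the ring holds a Morita–Baylis–Hillman-type unit: the C9 carbinol next to the ester-bearing C1=C10 alkene. A Nozaki–Hiyama–Kishi macrocyclisation of a (Z)-α-iodoenoate onto an α-angeloyloxy aldehyde closes this ring after the lactone, sets the C9 stereocentre and the ring-cis enoate in one operation, and gives the target directly because O8 already carries the angelate. The precursor is an open-chain trans-disubstituted α-methylene-γ-butyrolactone, built from (S)-citronellal through a 3-(bromomethyl)butenolide, a Barbier allylation that sets C7, and a Mitsunobu inversion that installs the angelate at C8.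

Key step: step 11

Numbering (germacrane-type, used throughout): C1=C10 is the ring alkene and C10 bears the methyl ester (C14); C4 bears the methyl group; C6 bears the lactone oxygen; C7 is the other ring-fusion carbon; C8 bears the angelate and C9 the hydroxyl; C11=C13 is the exocyclic methylene and C12 the lactone carbonyl. TBS = tert-butyl(dimethyl)silyl.

Assumption: (S,S)-ProPhenol is taken as the ligand enantiomer that directs the alkynylzinc to the Si face of 1; should the sense be opposite, its antipode is used.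

Step 1
Reactants: 1 (S)-citronellal; 2 tert-butyl(dimethyl)(prop-2-yn-1-yloxy)silane
Product: 4 (4R,6S)-1-{[tert-butyl(dimethyl)silyl]oxy}-6,10-dimethylundec-9-en-2-yn-4-ol, via methylzinc alkynide 3 (not isolated)
Conditions: 2, Me2Zn, (S,S)-ProPhenol (cat.), Ph3P=O (cat.), toluene, 0 °C; then 1, 0 °C to rt; aq NH4Cl
Reagents that add atoms: none
Why: Trost-type ProPhenol/zinc asymmetric alkynylation, in which the dinuclear zinc catalyst should deliver the alkynyl group to the Si face of the aldehyde and so set the new carbinol (C6) as R under catalyst control, the remote C4 methyl centre having little influence.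

Step 2
Reactants: 4 (4R,6S)-1-{[tert-butyl(dimethyl)silyl]oxy}-6,10-dimethylundec-9-en-2-yn-4-ol
Product: 6 (2Z,4R,6S)-1-{[tert-butyl(dimethyl)silyl]oxy}-2-iodo-6,10-dimethylundeca-2,9-dien-4-ol, via cyclic alkenylalanate 5 (not isolated)
Conditions: Red-Al, THF, 0 °C to rt; then I2, THF, −78 to 0 °C; aq Rochelle salt
Reagents that add atoms: iodine, II
Why: Hydroxyl-directed trans-hydroalumination of the propargylic alcohol places aluminium on the distal alkyne carbon through a five-membered alanate, and iodinolysis with retention should give the (Z)-γ-iodoallylic alcohol without touching a stereocentre.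

Step 3
Reactants: 6 (2Z,4R,6S)-1-{[tert-butyl(dimethyl)silyl]oxy}-2-iodo-6,10-dimethylundeca-2,9-dien-4-ol
Product: 7 (5R)-3-({[tert-butyl(dimethyl)silyl]oxy}methyl)-5-[(2S)-2,6-dimethylhept-5-en-1-yl]furan-2(5H)-one
Conditions: PdCl2(PPh3)2 (cat.), CO (1 atm), K2CO3, THF, rt
Reagents that add atoms: carbon monoxide, [C-]#[O+]
Why: Palladium-catalysed carbonylative lactonisation of a (Z)-γ-iodoallylic alcohol (oxidative addition, CO insertion, capture of the acyl-palladium by the cis hydroxyl) should close the butenolide with the C6 centre untouched.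

Step 4
Reactants: 7 (5R)-3-({[tert-butyl(dimethyl)silyl]oxy}methyl)-5-[(2S)-2,6-dimethylhept-5-en-1-yl]furan-2(5H)-one
Product: 8 (5R)-3-(bromomethyl)-5-[(2S)-2,6-dimethylhept-5-en-1-yl]furan-2(5H)-one
Conditions: Ph3PBr2, CH2Cl2, 0 °C to rt
Reagents that add atoms: dibromo(triphenyl)phosphorane, BrP(Br)(c1ccccc1)(c1ccccc1)c1ccccc1
Why: Direct conversion of a primary allylic silyl ether into the bromide with Ph3PBr2 (alkoxyphosphonium formation, SN2 by bromide) runs without base, which spares the acidic γ-hydrogen of the butenolide.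

Step 5
Reactants: 8 (5R)-3-(bromomethyl)-5-[(2S)-2,6-dimethylhept-5-en-1-yl]furan-2(5H)-one; 9 {[tert-butyl(dimethyl)silyl]oxy}acetaldehyde
Product: 10 (4R,5R)-4-[(1R)-2-{[tert-butyl(dimethyl)silyl]oxy}-1-hydroxyethyl]-5-[(2S)-2,6-dimethylhept-5-en-1-yl]-3-methylideneoxolan-2-one
Conditions: Zn dust, THF/sat. aq NH4Cl, 0 °C to rt
Reagents that add atoms: none
Why: Zinc-mediated Barbier allylation (SE2′) of the 2-(bromomethyl)butenolide should add the aldehyde at C7 anti to the C6 side chain (trans lactone) and, through a chair Zimmerman–Traxler transition state with the ring-fixed (E)-type allyl unit, give the anti carbinol (8R, the C8 epimer of the target) while unveiling the exocyclic methylene.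

Step 6
Reactants: 10 (4R,5R)-4-[(1R)-2-{[tert-butyl(dimethyl)silyl]oxy}-1-hydroxyethyl]-5-[(2S)-2,6-dimethylhept-5-en-1-yl]-3-methylideneoxolan-2-one; 11 angelic acid, (2Z)-2-methylbut-2-enoic acid
Product: 12 (1S)-2-{[tert-butyl(dimethyl)silyl]oxy}-1-[(2R,3S)-2-[(2S)-2,6-dimethylhept-5-en-1-yl]-4-methylidene-5-oxooxolan-3-yl]ethyl (2Z)-2-methylbut-2-enoate
Conditions: PPh3, DIAD (premixed), toluene, 0 °C; then 11, then 10, 0 °C to rt
Reagents that add atoms: none
Why: Mitsunobu esterification, in which angelate displaces the alkoxyphosphonium of the secondary alcohol by SN2 and inverts C8 (8R to 8S), under neutral conditions that should not isomerise the (Z)-angelate to the tiglate.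

Step 7
Reactants: 12 (1S)-2-{[tert-butyl(dimethyl)silyl]oxy}-1-[(2R,3S)-2-[(2S)-2,6-dimethylhept-5-en-1-yl]-4-methylidene-5-oxooxolan-3-yl]ethyl (2Z)-2-methylbut-2-enoate
Product: 14 (1S)-2-{[tert-butyl(dimethyl)silyl]oxy}-1-[(2R,3S)-4-methylidene-2-[(2S)-2-methyl-5-oxopentyl]-5-oxooxolan-3-yl]ethyl (2Z)-2-methylbut-2-enoate, via ozonide 13 (not isolated)
Conditions: O3, CH2Cl2, Sudan III (end-point indicator), −78 °C; then Me2S, −78 °C to rt
Reagents that add atoms: ozone, [O-][O+]=O
Why: Ozonolysis with a dye end point should cleave only the electron-rich trisubstituted isopropylidene alkene, the conjugated methylene lactone and angelate alkenes reacting far more slowly, and reductive work-up gives the C1 aldehyde.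

Step 8
Reactants: 14 (1S)-2-{[tert-butyl(dimethyl)silyl]oxy}-1-[(2R,3S)-4-methylidene-2-[(2S)-2-methyl-5-oxopentyl]-5-oxooxolan-3-yl]ethyl (2Z)-2-methylbut-2-enoate; 15 methyl (triphenyl-λ5-phosphanylidene)acetate
Product: 17 methyl (2Z,6S)-7-[(2R,3S)-3-[(1S)-2-{[tert-butyl(dimethyl)silyl]oxy}-1-{[(2Z)-2-methylbut-2-enoyl]oxy}ethyl]-4-methylidene-5-oxooxolan-2-yl]-2-iodo-6-methylhept-2-enoate, via iodo ylide 16 (not isolated)
Conditions: 15, NIS, CH2Cl2, −20 °C; then 14, −20 °C to rt
Reagents that add atoms: N-iodosuccinimide, O=C1CCC(=O)N1I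
Why: Wittig olefination with the α-iodo stabilised ylide formed in the flask by iodination of the ester ylide; as with stabilised ylides in general the ester should end up trans to the alkyl chain, which gives the (Z)-α-iodoenoate.

Step 9
Reactants: 17 methyl (2Z,6S)-7-[(2R,3S)-3-[(1S)-2-{[tert-butyl(dimethyl)silyl]oxy}-1-{[(2Z)-2-methylbut-2-enoyl]oxy}ethyl]-4-methylidene-5-oxooxolan-2-yl]-2-iodo-6-methylhept-2-enoate
Product: 18 methyl (2Z,6S)-7-[(2R,3S)-3-[(1S)-2-hydroxy-1-{[(2Z)-2-methylbut-2-enoyl]oxy}ethyl]-4-methylidene-5-oxooxolan-2-yl]-2-iodo-6-methylhept-2-enoate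
Conditions: HF·pyridine, pyridine/THF, 0 °C to rt
Reagents that add atoms: none
Why: Cleavage of the primary silyl ether by buffered HF·pyridine, whose weakly acidic medium should avoid the 1,2-acyl shift from O8 to O9 that basic fluoride would invite.

Step 10
Reactants: 18 methyl (2Z,6S)-7-[(2R,3S)-3-[(1S)-2-hydroxy-1-{[(2Z)-2-methylbut-2-enoyl]oxy}ethyl]-4-methylidene-5-oxooxolan-2-yl]-2-iodo-6-methylhept-2-enoate
Product: 19 methyl (2Z,6S)-2-iodo-6-methyl-7-[(2R,3S)-3-[(1S)-1-{[(2Z)-2-methylbut-2-enoyl]oxy}-2-oxoethyl]-4-methylidene-5-oxooxolan-2-yl]hept-2-enoate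
Conditions: Dess–Martin periodinane, NaHCO3, CH2Cl2, 0 °C to rt; used at once
Reagents that add atoms: none
Why: Dess–Martin oxidation of the primary alcohol under buffered, non-basic conditions should give the α-acyloxy aldehyde without epimerising C8.

Step 11
Reactants: 19 methyl (2Z,6S)-2-iodo-6-methyl-7-[(2R,3S)-3-[(1S)-1-{[(2Z)-2-methylbut-2-enoyl]oxy}-2-oxoethyl]-4-methylidene-5-oxooxolan-2-yl]hept-2-enoate
Product: 20 methyl (3aS,4S,5S,6E,10S,11aR)-5-hydroxy-10-methyl-3-methylidene-4-{[(2Z)-2-methylbut-2-enoyl]oxy}-2-oxo-2,3,3a,4,5,8,9,10,11,11a-decahydrocyclodeca[b]furan-6-carboxylate (the target)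
Conditions: CrCl2 (excess), NiCl2 (cat.), DMSO/THF, rt, slow addition of 19 (about 2 mM); aq work-up
Reagents that add atoms: none
Why: Ni(0), formed from NiCl2 by CrCl2, inserts into the C10–I bond of the (Z)-α-iodoenoate and transmetalates to an alkenylchromium(III) that adds to the tethered C9 aldehyde. This is the Nozaki–Hiyama–Kishi alkenyl iodide–aldehyde macrocyclisation, the type of closure used for ten-membered germacranolide carbocycles. The ten-membered ring closes in a 10-exo-trig mode after the γ-lactone is in place, and the (Z)-iodide geometry is carried into the ring-cis (E by CIP) C1=C10 enoate. The new C9 centre is controlled by C8: with the C8–O bond anti to the forming C9–C10 bond (polar Felkin–Anh) and the tether holding C10 gauche to C7, the chromium-bound carbonyl oxygen lies outside the closing ring, so C10 should attack the Si face and give the (9S) alcohol trans to the angelate. The step needs cyclisation over oligomerisation and addition to the aldehyde only: high dilution and the trans-lactone, which holds both chains on neighbouring ring carbons, favour closure, and organochromium reagents leave the esters, the lactone and the conjugated acceptors alone. The chromium alkoxide gives the free C9 hydroxyl on work-up, so the product is the target itself.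

Compound list
1 | (S)-citronellal, (3S)-3,7-dimethyloct-6-enal | O=CC[C@@H](C)CCC=C(C)C | starting material
2 | tert-butyl(dimethyl)(prop-2-yn-1-yloxy)silane | C#CCO[Si](C)(C)C(C)(C)C | starting material
3 | methyl{3-[(tert-butyldimethylsilyl)oxy]prop-1-yn-1-yl}zinc (methylzinc alkynide) | C[Zn]C#CCO[Si](C)(C)C(C)(C)C | intermediate (not isolated)
4 | (4R,6S)-1-{[tert-butyl(dimethyl)silyl]oxy}-6,10-dimethylundec-9-en-2-yn-4-ol | O[C@@H](C#CCO[Si](C)(C)C(C)(C)C)C[C@@H](C)CCC=C(C)C | intermediate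
5 | sodium cyclic alkenylalanate of 4 (2,5-dihydro-1,2-oxaluminole with two 2-methoxyethoxy groups on Al, Al bound to O4 and to C2 of the chain) | [Na+].COCCO[Al-]1(OCCOC)O[C@H](C[C@@H](C)CCC=C(C)C)C=C1CO[Si](C)(C)C(C)(C)C | intermediate (not isolated)
6 | (2Z,4R,6S)-1-{[tert-butyl(dimethyl)silyl]oxy}-2-iodo-6,10-dimethylundeca-2,9-dien-4-ol | O[C@@H](/C=C(\I)CO[Si](C)(C)C(C)(C)C)C[C@@H](C)CCC=C(C)C | intermediate
7 | (5R)-3-({[tert-butyl(dimethyl)silyl]oxy}methyl)-5-[(2S)-2,6-dimethylhept-5-en-1-yl]furan-2(5H)-one | O=C1O[C@H](C[C@@H](C)CCC=C(C)C)C=C1CO[Si](C)(C)C(C)(C)C | intermediate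
8 | (5R)-3-(bromomethyl)-5-[(2S)-2,6-dimethylhept-5-en-1-yl]furan-2(5H)-one | O=C1O[C@H](C[C@@H](C)CCC=C(C)C)C=C1CBr | intermediate
9 | {[tert-butyl(dimethyl)silyl]oxy}acetaldehyde | O=CCO[Si](C)(C)C(C)(C)C | starting material
10 | (4R,5R)-4-[(1R)-2-{[tert-butyl(dimethyl)silyl]oxy}-1-hydroxyethyl]-5-[(2S)-2,6-dimethylhept-5-en-1-yl]-3-methylideneoxolan-2-one | C=C1C(=O)O[C@H](C[C@@H](C)CCC=C(C)C)[C@H]1[C@@H](O)CO[Si](C)(C)C(C)(C)C | intermediate
11 | angelic acid, (2Z)-2-methylbut-2-enoic acid | C/C=C(/C)C(=O)O | starting material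
12 | (1S)-2-{[tert-butyl(dimethyl)silyl]oxy}-1-[(2R,3S)-2-[(2S)-2,6-dimethylhept-5-en-1-yl]-4-methylidene-5-oxooxolan-3-yl]ethyl (2Z)-2-methylbut-2-enoate | C=C1C(=O)O[C@H](C[C@@H](C)CCC=C(C)C)[C@H]1[C@H](OC(=O)/C(C)=C\C)CO[Si](C)(C)C(C)(C)C | intermediate
13 | secondary ozonide of 12 (3,3-dimethyl-1,2,4-trioxolane at the former isopropylidene alkene, mixture at the new ring carbon) | C=C1C(=O)O[C@H](C[C@@H](C)CCC2OOC(C)(C)O2)[C@H]1[C@H](OC(=O)/C(C)=C\C)CO[Si](C)(C)C(C)(C)C | intermediate (not isolated)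
14 | (1S)-2-{[tert-butyl(dimethyl)silyl]oxy}-1-[(2R,3S)-4-methylidene-2-[(2S)-2-methyl-5-oxopentyl]-5-oxooxolan-3-yl]ethyl (2Z)-2-methylbut-2-enoate | C=C1C(=O)O[C@H](C[C@@H](C)CCC=O)[C@H]1[C@H](OC(=O)/C(C)=C\C)CO[Si](C)(C)C(C)(C)C | intermediate
15 | methyl (triphenyl-λ5-phosphanylidene)acetate | COC(=O)C=P(c1ccccc1)(c1ccccc1)c1ccccc1 | starting material
16 | methyl iodo(triphenyl-λ5-phosphanylidene)acetate (iodo ylide) | COC(=O)C(I)=P(c1ccccc1)(c1ccccc1)c1ccccc1 | intermediate (not isolated)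
17 | methyl (2Z,6S)-7-[(2R,3S)-3-[(1S)-2-{[tert-butyl(dimethyl)silyl]oxy}-1-{[(2Z)-2-methylbut-2-enoyl]oxy}ethyl]-4-methylidene-5-oxooxolan-2-yl]-2-iodo-6-methylhept-2-enoate | C=C1C(=O)O[C@H](C[C@@H](C)CC/C=C(\I)C(=O)OC)[C@H]1[C@H](OC(=O)/C(C)=C\C)CO[Si](C)(C)C(C)(C)C | intermediate
18 | methyl (2Z,6S)-7-[(2R,3S)-3-[(1S)-2-hydroxy-1-{[(2Z)-2-methylbut-2-enoyl]oxy}ethyl]-4-methylidene-5-oxooxolan-2-yl]-2-iodo-6-methylhept-2-enoate | C=C1C(=O)O[C@H](C[C@@H](C)CC/C=C(\I)C(=O)OC)[C@H]1[C@H](OC(=O)/C(C)=C\C)CO | intermediate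
19 | methyl (2Z,6S)-2-iodo-6-methyl-7-[(2R,3S)-3-[(1S)-1-{[(2Z)-2-methylbut-2-enoyl]oxy}-2-oxoethyl]-4-methylidene-5-oxooxolan-2-yl]hept-2-enoate | C=C1C(=O)O[C@H](C[C@@H](C)CC/C=C(\I)C(=O)OC)[C@H]1[C@H](OC(=O)/C(C)=C\C)C=O | intermediate
20 | methyl (3aS,4S,5S,6E,10S,11aR)-5-hydroxy-10-methyl-3-methylidene-4-{[(2Z)-2-methylbut-2-enoyl]oxy}-2-oxo-2,3,3a,4,5,8,9,10,11,11a-decahydrocyclodeca[b]furan-6-carboxylate | C=C1C(=O)O[C@@H]2C[C@@H](C)CC/C=C(/C(=O)OC)[C@H](O)[C@@H](OC(=O)/C(C)=C\C)[C@@H]12 | target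

Total step count: 11. Longest linear sequence: 11 steps, from (S)-citronellal 1.

Steps most likely to fail

1. Step 11. The ester-bearing alkenylchromium may form slowly or be protonated before it adds (loss of iodine without ring closure), the open chain may oligomerise, and attack on the Re face would give the C9 epimer. The fallback closes the same ring by ring-closing metathesis and sets out from aldehyde 14. Wittig methylenation (Ph3P=CH2, THF, −78 °C) should give (1S)-2-{[tert-butyl(dimethyl)silyl]oxy}-1-[(2R,3S)-4-methylidene-2-[(2S)-2-methylhex-5-en-1-yl]-5-oxooxolan-3-yl]ethyl (2Z)-2-methylbut-2-enoate F1. Desilylation with HF·pyridine gives the primary alcohol (1S)-2-hydroxy-1-[(2R,3S)-4-methylidene-2-[(2S)-2-methylhex-5-en-1-yl]-5-oxooxolan-3-yl]ethyl (2Z)-2-methylbut-2-enoate F2, and Dess–Martin oxidation gives the aldehyde (1S)-1-[(2R,3S)-4-methylidene-2-[(2S)-2-methylhex-5-en-1-yl]-5-oxooxolan-3-yl]-2-oxoethyl (2Z)-2-methylbut-2-enoate F3. Addition of [1-(methoxycarbonyl)vinyl]diisobutylalane (from methyl propiolate, DIBAL-H and NMO) gives, after separation of the C9 epimers, methyl (3S,4S)-3-hydroxy-2-methylidene-4-{[(2Z)-2-methylbut-2-enoyl]oxy}-4-[(2R,3S)-4-methylidene-2-[(2S)-2-methylhex-5-en-1-yl]-5-oxooxolan-3-yl]butanoate F4. Ring-closing metathesis of F4 (Hoveyda–Grubbs II, toluene, 80 °C, high dilution) between the terminal alkene and the 2-substituted acrylate should then form the ring-cis C1=C10 enoate and return to the route at 20.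

2. Step 6. The activated, β-branched secondary alcohol may eliminate towards C7, react with partial retention through participation of the lactone carbonyl, or give tiglate by phosphine-induced isomerisation of the angelate. The fallback sets the C8 configuration in the C–C bond formation instead of by inversion and sets out from bromide 8. Palladium-catalysed stannylation (Bu3SnSnBu3, Pd(PPh3)4) gives (5R)-5-[(2S)-2,6-dimethylhept-5-en-1-yl]-3-[(tributylstannyl)methyl]furan-2(5H)-one F5. Its BF3·OEt2-promoted addition to aldehyde 9 at −78 °C runs through an open antiperiplanar transition state, which is syn-selective whatever the allyl geometry, and gives (4R,5R)-4-[(1S)-2-{[tert-butyl(dimethyl)silyl]oxy}-1-hydroxyethyl]-5-[(2S)-2,6-dimethylhept-5-en-1-yl]-3-methylideneoxolan-2-one F6, the C8 epimer of 10. Esterification of F6 with angelic acid 11 with retention (2,4,6-trichlorobenzoyl chloride, Et3N, toluene, 80 °C) comes back to the route at 12.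

3. Step 1. With an α-unbranched aldehyde, aldol self-condensation can compete with alkynylation and the facial discrimination of the catalyst may be incomplete, which would lower the configurational purity at C6. The fallback sets the centre by reduction and sets out from 1 and 2. Addition of the lithium acetylide of 2 (n-BuLi, THF, −78 °C) to 1 gives the epimeric mixture (4RS,6S)-1-{[tert-butyl(dimethyl)silyl]oxy}-6,10-dimethylundec-9-en-2-yn-4-ol F7, and oxidation (MnO2 or Dess–Martin periodinane) gives the ynone (6S)-1-{[tert-butyl(dimethyl)silyl]oxy}-6,10-dimethylundec-9-en-2-yn-4-one F8. Noyori transfer hydrogenation of F8 with RuCl[(R,R)-TsDPEN](p-cymene) in 2-propanol, in which the alkynyl group plays the role of the unsaturated substituent, should give the (4R) alcohol and come back to the route at 4.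

Further compounds
F1 | step 11 | (1S)-2-{[tert-butyl(dimethyl)silyl]oxy}-1-[(2R,3S)-4-methylidene-2-[(2S)-2-methylhex-5-en-1-yl]-5-oxooxolan-3-yl]ethyl (2Z)-2-methylbut-2-enoate | C=C1C(=O)O[C@H](C[C@@H](C)CCC=C)[C@H]1[C@H](OC(=O)/C(C)=C\C)CO[Si](C)(C)C(C)(C)C
F2 | step 11 | (1S)-2-hydroxy-1-[(2R,3S)-4-methylidene-2-[(2S)-2-methylhex-5-en-1-yl]-5-oxooxolan-3-yl]ethyl (2Z)-2-methylbut-2-enoate | C=C1C(=O)O[C@H](C[C@@H](C)CCC=C)[C@H]1[C@H](OC(=O)/C(C)=C\C)CO
F3 | step 11 | (1S)-1-[(2R,3S)-4-methylidene-2-[(2S)-2-methylhex-5-en-1-yl]-5-oxooxolan-3-yl]-2-oxoethyl (2Z)-2-methylbut-2-enoate | C=C1C(=O)O[C@H](C[C@@H](C)CCC=C)[C@H]1[C@H](OC(=O)/C(C)=C\C)C=O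
F4 | step 11 | methyl (3S,4S)-3-hydroxy-2-methylidene-4-{[(2Z)-2-methylbut-2-enoyl]oxy}-4-[(2R,3S)-4-methylidene-2-[(2S)-2-methylhex-5-en-1-yl]-5-oxooxolan-3-yl]butanoate | C=C1C(=O)O[C@H](C[C@@H](C)CCC=C)[C@H]1[C@H](OC(=O)/C(C)=C\C)[C@@H](O)C(=C)C(=O)OC
F5 | step 6 | (5R)-5-[(2S)-2,6-dimethylhept-5-en-1-yl]-3-[(tributylstannyl)methyl]furan-2(5H)-one | O=C1O[C@H](C[C@@H](C)CCC=C(C)C)C=C1C[Sn](CCCC)(CCCC)CCCC
F6 | step 6 | (4R,5R)-4-[(1S)-2-{[tert-butyl(dimethyl)silyl]oxy}-1-hydroxyethyl]-5-[(2S)-2,6-dimethylhept-5-en-1-yl]-3-methylideneoxolan-2-one | C=C1C(=O)O[C@H](C[C@@H](C)CCC=C(C)C)[C@H]1[C@H](O)CO[Si](C)(C)C(C)(C)C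
F7 | step 1 | (4RS,6S)-1-{[tert-butyl(dimethyl)silyl]oxy}-6,10-dimethylundec-9-en-2-yn-4-ol | OC(C#CCO[Si](C)(C)C(C)(C)C)C[C@@H](C)CCC=C(C)C
F8 | step 1 | (6S)-1-{[tert-butyl(dimethyl)silyl]oxy}-6,10-dimethylundec-9-en-2-yn-4-one | O=C(C#CCO[Si](C)(C)C(C)(C)C)C[C@@H](C)CCC=C(C)C
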